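**Plan**

- Numbering: ring O1–O2–C3–C4–C5; C3 carries CH3 and CH2CO2Me, C5 carries CH3 and the chain C6–C20 (12E,14E,17Z). Both C3 and C5 are quaternary carbons bound to a peroxide oxygen, each with a methyl and a CH2 arm, arms trans. Cutting the chain back to C6–C7 therefore leaves a C2-symmetric 3,5-dimethyl-1,2-dioxolane-3,5-diacetate whose ring carbons are the ketal carbons of acetylacetone peroxide.
- Retrosynthetic cuts: C14=C15 (Julia–Kocienski), C12=C13 (Wittig), C7–C8 (Wittig, then diimide), and finally both exocyclic bonds C3–CH2 and C5–C6 together (twofold peroxycarbenium alkylation of a bis-perketal).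
- Forward order: the peroxide ring is made first from acetylacetone and H2O2 and is never opened; both arms are attached in one operation; one arm is released enzymatically and grown C7 → C12 → C14; the C15–C20 sulfone from (Z)-hex-3-en-1-ol is joined last.
- Stereochemistry: the trans relation at C3/C5 comes from anti attack in the second substitution plus removal of the meso isomer; absolute configuration comes from an esterase kinetic resolution; 12E from a stabilised Wittig, 14E from the Julia–Kocienski step, 17Z bought in with the C6 alcohol.

Key step: step 3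

Assumption: pig liver esterase is taken to hydrolyse the (3R,5R) enantiomer of 7 faster than the (3S,5S) one; the sense and degree of this preference must be found by experiment, and the configuration of 8 is to be confirmed by correlation before it is carried forward.

**Route**

Step 1
Reactants: 1 acetylacetone; 2 hydrogen peroxide
Product: 3 3,5-dimethyl-1,2-dioxolane-3,5-diol (cis/trans mixture)
Conditions: 30% aq. H2O2 (1.0 equiv), H2O, 0 °C → rt, no catalyst; small scale, blast shield, product kept moist or in solution
Reagents that add atoms: none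
Why: Uncatalysed twofold peroxy-hemiketalisation of the 1,3-diketone by one equivalent of H2O2 closes the five-membered peroxide ring (the reaction that gives the main component of acetylacetone peroxide), and the cis/trans mixture is of no consequence because both carbons are ionised in step 3.

Step 2
Reactants: 3 3,5-dimethyl-1,2-dioxolane-3,5-diol
Product: 4 3,5-dimethoxy-3,5-dimethyl-1,2-dioxolane (cis/trans mixture)
Conditions: MeOH (solvent), camphorsulfonic acid (cat.), 3 Å molecular sieves, 0 °C → rt; NaHCO3; not concentrated to dryness
Reagents that add atoms: methanol, CO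
Why: Acid-catalysed ketalisation exchanges both hemiperketal hydroxyls for methoxy through the ring-stabilised peroxycarbenium ion, the standard conversion of 3-hydroxy- into 3-alkoxy-1,2-dioxolanes, and the isomer mixture is again used as such.

Step 3
Reactants: 4 3,5-dimethoxy-3,5-dimethyl-1,2-dioxolane; 5 tert-butyl[(1-methoxyethenyl)oxy]dimethylsilane (two equivalents consumed)
Product: 7 dimethyl 2,2'-[(3R,5R)-3,5-dimethyl-1,2-dioxolane-3,5-diyl]diacetate (trans; racemic; the (3R,5R) enantiomer is drawn), via mono-adduct 6 (not isolated)
Conditions: TiCl4 (2.2 equiv), 5 (3 equiv), CH2Cl2, −78 °C; aq. NaHCO3; chromatography to separate the racemic trans diester from the meso cis isomer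
Reagents that add atoms: none
Why: TiCl4 ionises one methoxy group of 4 to a 1,2-dioxolan-3-ylium (peroxycarbenium) ion, the silyl ketene acetal captures it at carbon to give mono-adduct 6, and the remaining perketal of 6 ionises and is captured in the same way, so that the exocyclic C3–CH2 and C5–C6 bonds are formed at the two quaternary ring carbons. The closest known reaction is the Lewis-acid-mediated (Mukaiyama-type) substitution of 3-alkoxy-1,2-dioxolanes by silyl ketene acetals, and each of the two events is of that type, here run in succession on one ring. No ring is closed, since the peroxide ring is carried in intact from 4. The first centre forms without bias; at the second, the planar cation is attacked anti to the larger CH2CO2Me arm on the far ring carbon (1,3-induction across the five-membered ring, possibly reinforced if the ester carbonyl of that arm shields its own face of the cation), which favours the C2-symmetric trans diester over the meso cis isomer. The step therefore needs trans over cis selectivity, which the substrate secures only modestly, so chromatographic separation is part of the step, the isomers being told apart by the ring CH2 protons (equivalent in the trans compound, an AB pair in the meso compound). Low temperature and an excess of 5 are used so that capture outruns proton loss or O–O heterolysis of the cation.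

Step 4
Reactants: 7 racemic trans diester
Product: 8 2-[(3R,5R)-5-(2-methoxy-2-oxoethyl)-3,5-dimethyl-1,2-dioxolan-3-yl]acetic acid
Conditions: pig liver esterase, 0.1 M phosphate buffer pH 7.2 with 10% acetone, 25 °C, stopped below half conversion; unreacted diester extracted at pH 8, then acidification to pH 3 and extraction
Reagents that add atoms: water, O
Why: Enzymatic kinetic resolution by ester hydrolysis, in which each ester arm hangs from a quaternary carbon carrying methyl, oxygen and methylene (the local pattern pig liver esterase discriminates in dimethyl 3-hydroxy-3-methylglutarate), the two arms of one enantiomer are homotopic so only one half-acid can form, and the anionic half-ester is a poor substrate so the reaction stops there, which selects rather than creates the configuration at both stereocentres.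

Step 5
Reactants: 8 (3R,5R) half-acid
Product: 9 methyl 2-[(3R,5S)-5-(2-hydroxyethyl)-3,5-dimethyl-1,2-dioxolan-3-yl]acetate
Conditions: BH3·THF (1.5 equiv), THF, 0 °C → rt; MeOH quench
Reagents that add atoms: none
Why: Borane reduces the carboxylic acid chemoselectively through its acyloxyborane while the methyl ester is left, and a dialkyl peroxide is not attacked by BH3 at 0 °C, as hydroborations carried out on endoperoxide-bearing alkenes indicate.

Step 6
Reactants: 9 hydroxy ester
Product: 10 methyl 2-[(3R,5R)-3,5-dimethyl-5-(2-oxoethyl)-1,2-dioxolan-3-yl]acetate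
Conditions: Dess–Martin periodinane, NaHCO3, CH2Cl2, 0 °C → rt; used at once
Reagents that add atoms: none
Why: Dess–Martin oxidation under buffered, non-basic conditions delivers the β-peroxy aldehyde without enolisation and hence without β-elimination of the peroxide.

Step 7
Reactants: 10 β-peroxy aldehyde; 11 (4-carboxybutyl)triphenylphosphonium bromide
Product: 13 (5Z)-7-[(3S,5R)-5-(2-methoxy-2-oxoethyl)-3,5-dimethyl-1,2-dioxolan-3-yl]hept-5-enoic acid (Z expected as major isomer; geometry immaterial), via carboxylate ylide 12 (not isolated)
Conditions: 11 (1.3 equiv), NaN(SiMe3)2 (2.5 equiv), THF, 0 °C; then 10, −78 → 0 °C; aq. NaH2PO4 to pH 4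
Reagents that add atoms: none
Why: Wittig olefination with the non-stabilised carboxylate ylide 12, in which addition to the aldehyde at −78 °C outruns enolisation of the β-peroxy aldehyde and of the ester, the ring fragment serves only as electrophile so no carbanion is generated near the O–O bond, and the Z/E ratio is irrelevant because the alkene is saturated in step 8.

Step 8
Reactants: 13 alkenoic acid
Product: 14 7-[(3S,5R)-5-(2-methoxy-2-oxoethyl)-3,5-dimethyl-1,2-dioxolan-3-yl]heptanoic acid
Conditions: KO2CN=NCO2K (excess, in portions), AcOH, MeOH/CH2Cl2, 0 °C → rt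
Reagents that add atoms: none
Why: Diimide reduction, in which HN=NH made in the flask delivers H2 to the C=C bond through a concerted six-membered transition state and leaves untouched the O–O bond, which catalytic hydrogenation would cleave, as well as the ester and the acid.

Step 9
Reactants: 14 saturated acid
Product: 15 methyl 2-[(3R,5S)-5-(7-hydroxyheptyl)-3,5-dimethyl-1,2-dioxolan-3-yl]acetate
Conditions: BH3·THF (1.5 equiv), THF, 0 °C → rt; MeOH quench
Reagents that add atoms: none
Why: Second chemoselective borane reduction of a carboxylic acid beside the methyl ester and the peroxide, on the same grounds as step 5.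

Step 10
Reactants: 15 C12 alcohol
Product: 16 methyl 2-[(3R,5S)-3,5-dimethyl-5-(7-oxoheptyl)-1,2-dioxolan-3-yl]acetate
Conditions: Dess–Martin periodinane, NaHCO3, CH2Cl2, 0 °C → rt
Reagents that add atoms: none
Why: Dess–Martin oxidation of the primary alcohol under the buffered conditions of step 6, giving an aldehyde that is remote from the peroxide and not prone to elimination.

Step 11
Reactants: 16 C12 aldehyde; 17 (triphenyl-λ5-phosphanylidene)acetaldehyde
Product: 18 methyl 2-[(3R,5S)-3,5-dimethyl-5-[(7E)-9-oxonon-7-en-1-yl]-1,2-dioxolan-3-yl]acetate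
Conditions: 17 (1.5 equiv), toluene, 70 °C
Reagents that add atoms: none
Why: Wittig olefination with the stabilised formylmethylene ylide needs no added base, gives the 12E enal under the usual E preference of stabilised ylides, and stops at the enal because the ylide reacts much faster with the saturated aldehyde than with the conjugated product.

Step 12
Reactants: 19 (3Z)-hex-3-en-1-ol; 20 1-phenyl-1H-tetrazole-5-thiol
Product: 21 5-{[(3Z)-hex-3-en-1-yl]sulfanyl}-1-phenyl-1H-tetrazole
Conditions: PPh3, DIAD, THF, 0 °C → rt
Reagents that add atoms: none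
Why: Mitsunobu thioetherification, in which the activated primary alcohol is displaced at sulfur by the acidic tetrazolethiol and the Z alkene is not touched.

Step 13
Reactants: 21 sulfide; 2 hydrogen peroxide
Product: 22 5-{[(3Z)-hex-3-en-1-yl]sulfonyl}-1-phenyl-1H-tetrazole
Conditions: (NH4)6Mo7O24·4H2O (10 mol %), 30% aq. H2O2, EtOH, 0 °C → rt
Reagents that add atoms: none
Why: Molybdate-catalysed H2O2 oxidation of the sulfide to the sulfone through peroxomolybdate species is selective for sulfur over the isolated Z alkene.

Step 14
Reactants: 18 enal; 22 sulfone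
Product: 24 methyl 2-[(3R,5S)-3,5-dimethyl-5-[(7E,9E,12Z)-pentadeca-7,9,12-trien-1-yl]-1,2-dioxolan-3-yl]acetate (target CNP0297319.1), via potassium sulfonyl carbanion 23 (not isolated)
Conditions: 22 (1.3 equiv), KN(SiMe3)2 (1.2 equiv), DME, −55 °C, 20 min; then 18, −55 °C → rt
Reagents that add atoms: none
Why: Julia–Kocienski olefination, in which the premetalated sulfone 23 adds to the enal and Smiles rearrangement with loss of SO2 and the tetrazololate forms C14=C15, expected mainly E for an unbranched sulfone with a conjugated aldehyde, while premetalation ensures that no free amide base meets the β-peroxy ester or the doubly allylic C16 position of the product.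

**Compound list**

1 | acetylacetone (pentane-2,4-dione) | CC(=O)CC(C)=O | starting material
2 | hydrogen peroxide | OO | starting material
3 | 3,5-dimethyl-1,2-dioxolane-3,5-diol (cis/trans mixture) | CC1(O)CC(C)(O)OO1 | intermediate
4 | 3,5-dimethoxy-3,5-dimethyl-1,2-dioxolane (cis/trans mixture) | COC1(C)CC(C)(OC)OO1 | intermediate
5 | tert-butyl[(1-methoxyethenyl)oxy]dimethylsilane | C=C(OC)O[Si](C)(C)C(C)(C)C | starting material
6 | methyl 2-(5-methoxy-3,5-dimethyl-1,2-dioxolan-3-yl)acetate (mono-adduct, isomer mixture, not isolated) | COC(=O)CC1(C)CC(C)(OC)OO1 | intermediate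
7 | dimethyl 2,2'-[(3R,5R)-3,5-dimethyl-1,2-dioxolane-3,5-diyl]diacetate (trans, racemic; (3R,5R) enantiomer drawn) | COC(=O)C[C@@]1(C)C[C@](C)(CC(=O)OC)OO1 | intermediate
8 | 2-[(3R,5R)-5-(2-methoxy-2-oxoethyl)-3,5-dimethyl-1,2-dioxolan-3-yl]acetic acid | OC(=O)C[C@@]1(C)C[C@](C)(CC(=O)OC)OO1 | intermediate
9 | methyl 2-[(3R,5S)-5-(2-hydroxyethyl)-3,5-dimethyl-1,2-dioxolan-3-yl]acetate | OCC[C@@]1(C)C[C@](C)(CC(=O)OC)OO1 | intermediate
10 | methyl 2-[(3R,5R)-3,5-dimethyl-5-(2-oxoethyl)-1,2-dioxolan-3-yl]acetate | O=CC[C@@]1(C)C[C@](C)(CC(=O)OC)OO1 | intermediate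
11 | (4-carboxybutyl)triphenylphosphonium bromide | OC(=O)CCCC[P+](c1ccccc1)(c1ccccc1)c1ccccc1.[Br-] | starting material
12 | sodium 5-(triphenyl-λ5-phosphanylidene)pentanoate (ylide, not isolated) | [Na+].[O-]C(=O)CCCC=P(c1ccccc1)(c1ccccc1)c1ccccc1 | intermediate
13 | (5Z)-7-[(3S,5R)-5-(2-methoxy-2-oxoethyl)-3,5-dimethyl-1,2-dioxolan-3-yl]hept-5-enoic acid | OC(=O)CCC/C=C\C[C@@]1(C)C[C@](C)(CC(=O)OC)OO1 | intermediate
14 | 7-[(3S,5R)-5-(2-methoxy-2-oxoethyl)-3,5-dimethyl-1,2-dioxolan-3-yl]heptanoic acid | OC(=O)CCCCCC[C@@]1(C)C[C@](C)(CC(=O)OC)OO1 | intermediate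
15 | methyl 2-[(3R,5S)-5-(7-hydroxyheptyl)-3,5-dimethyl-1,2-dioxolan-3-yl]acetate | OCCCCCCC[C@@]1(C)C[C@](C)(CC(=O)OC)OO1 | intermediate
16 | methyl 2-[(3R,5S)-3,5-dimethyl-5-(7-oxoheptyl)-1,2-dioxolan-3-yl]acetate | O=CCCCCCC[C@@]1(C)C[C@](C)(CC(=O)OC)OO1 | intermediate
17 | (triphenyl-λ5-phosphanylidene)acetaldehyde | O=CC=P(c1ccccc1)(c1ccccc1)c1ccccc1 | starting material
18 | methyl 2-[(3R,5S)-3,5-dimethyl-5-[(7E)-9-oxonon-7-en-1-yl]-1,2-dioxolan-3-yl]acetate | O=C/C=C/CCCCCC[C@@]1(C)C[C@](C)(CC(=O)OC)OO1 | intermediate
19 | (3Z)-hex-3-en-1-ol | CC/C=C\CCO | starting material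
20 | 1-phenyl-1H-tetrazole-5-thiol | Sc1nnnn1-c1ccccc1 | starting material
21 | 5-{[(3Z)-hex-3-en-1-yl]sulfanyl}-1-phenyl-1H-tetrazole | CC/C=C\CCSc1nnnn1-c1ccccc1 | intermediate
22 | 5-{[(3Z)-hex-3-en-1-yl]sulfonyl}-1-phenyl-1H-tetrazole | CC/C=C\CCS(=O)(=O)c1nnnn1-c1ccccc1 | intermediate
23 | potassium salt of the α-sulfonyl carbanion of 22 (not isolated) | [K+].CC/C=C\C[CH-]S(=O)(=O)c1nnnn1-c1ccccc1 | intermediate
24 | methyl 2-[(3R,5S)-3,5-dimethyl-5-[(7E,9E,12Z)-pentadeca-7,9,12-trien-1-yl]-1,2-dioxolan-3-yl]acetate | CC/C=C\C/C=C/C=C/CCCCCC[C@@]1(C)C[C@](C)(CC(=O)OC)OO1 | target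

**Step count and risks**

Total steps: 14 (steps 1–11 and 14 on the main line; steps 12–13 prepare the sulfone). Longest linear sequence: 12 steps (1 → 11, then 14).

Steps most likely to fail:

1. Step 3. What may go wrong: the second ionisation may stall or be diverted once the Lewis-basic ester arm is in place, the dioxolanylium ion may lose a proton or suffer O–O heterolysis before it is captured, and attack at the second centre may show too little facial preference for a practical separation. Fallback, from 4 back to 7: the same bis-perketal is treated with allyltrimethylsilane and TiCl4 in CH2Cl2 at −78 °C, the most dependable trap for peroxycarbenium ions and one that leaves no Lewis-basic group on the ring. After removal of the meso isomer this should give racemic trans-3,5-dimethyl-3,5-di(prop-2-en-1-yl)-1,2-dioxolane F1. Ozonolysis (O3, CH2Cl2, −78 °C, then Me2S) would give 2,2'-(trans-3,5-dimethyl-1,2-dioxolane-3,5-diyl)diacetaldehyde F2, and Pinnick oxidation (NaClO2, NaH2PO4, 2-methylbut-2-ene, t-BuOH/H2O) would give 2,2'-(trans-3,5-dimethyl-1,2-dioxolane-3,5-diyl)diacetic acid F3, which also offers a crystallisation handle for removing residual meso material. Esterification with Me3SiCHN2 in MeOH/toluene returns the route to 7.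

2. Step 4. What may go wrong: poor discrimination between the enantiomers, the opposite sense of preference, or slow turnover of an ester next to a quaternary carbon. Fallback, from 7 back to 8: one equivalent of LiOH in THF/H2O at 0 °C should give racemic 2-[5-(2-methoxy-2-oxoethyl)-3,5-dimethyl-1,2-dioxolan-3-yl]acetic acid F4 (statistical; diester and diacid are recycled). This is resolved by fractional crystallisation with the 1-phenylethylamine enantiomer that delivers the drawn configuration (both to be tried), collecting the 1-phenylethylammonium salt of the (3R,5R) half-acid F5. Acidification then releases 8.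

3. Step 14. What may go wrong: erosion of E selectivity at C14=C15 because the aldehyde is conjugated, and base-induced damage (deprotonation next to the ester with opening of the β-peroxy ester, or migration of the skipped double bonds). Fallback, from 16 (with 19) to 24: Ohira–Bestmann homologation of 16 (dimethyl (1-diazo-2-oxopropyl)phosphonate, K2CO3, MeOH, 0 °C) should give the terminal alkyne methyl 2-[(3R,5S)-3,5-dimethyl-5-(oct-7-yn-1-yl)-1,2-dioxolan-3-yl]acetate F6. Hydroboration with pinacolborane catalysed by Cp2Zr(H)Cl should give the (E)-alkenylboronate methyl 2-[(3R,5S)-3,5-dimethyl-5-[(7E)-8-(4,4,5,5-tetramethyl-1,3,2-dioxaborolan-2-yl)oct-7-en-1-yl]-1,2-dioxolan-3-yl]acetate F7. Separately, 19 is oxidised with Dess–Martin periodinane to (3Z)-hex-3-enal F8 and converted by Takai iodo-olefination (CrCl2, CHI3, THF; chromium meets only this peroxide-free piece) into (1E,4Z)-1-iodohepta-1,4-diene F9. Suzuki–Miyaura coupling of F7 with F9 (Pd(PPh3)4, aqueous K3PO4, THF, rt) forms C13–C14 with both diene geometries fixed beforehand and should give 24.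

**Further compounds**

F1 | step 3 | trans-3,5-dimethyl-3,5-di(prop-2-en-1-yl)-1,2-dioxolane (racemic) | C=CC[C@@]1(C)C[C@](C)(CC=C)OO1
F2 | step 3 | 2,2'-(trans-3,5-dimethyl-1,2-dioxolane-3,5-diyl)diacetaldehyde (racemic) | O=CC[C@@]1(C)C[C@](C)(CC=O)OO1
F3 | step 3 | 2,2'-(trans-3,5-dimethyl-1,2-dioxolane-3,5-diyl)diacetic acid (racemic) | OC(=O)C[C@@]1(C)C[C@](C)(CC(=O)O)OO1
F4 | step 4 | 2-[5-(2-methoxy-2-oxoethyl)-3,5-dimethyl-1,2-dioxolan-3-yl]acetic acid (trans, racemic; one enantiomer drawn) | OC(=O)C[C@@]1(C)C[C@](C)(CC(=O)OC)OO1
F5 | step 4 | 1-phenylethylammonium 2-[(3R,5R)-5-(2-methoxy-2-oxoethyl)-3,5-dimethyl-1,2-dioxolan-3-yl]acetate (the structure does not show the hand of the amine) | CC([NH3+])c1ccccc1.[O-]C(=O)C[C@@]1(C)C[C@](C)(CC(=O)OC)OO1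
F6 | step 14 | methyl 2-[(3R,5S)-3,5-dimethyl-5-(oct-7-yn-1-yl)-1,2-dioxolan-3-yl]acetate | C#CCCCCCC[C@@]1(C)C[C@](C)(CC(=O)OC)OO1
F7 | step 14 | methyl 2-[(3R,5S)-3,5-dimethyl-5-[(7E)-8-(4,4,5,5-tetramethyl-1,3,2-dioxaborolan-2-yl)oct-7-en-1-yl]-1,2-dioxolan-3-yl]acetate | CC1(C)OB(/C=C/CCCCCC[C@@]2(C)C[C@](C)(CC(=O)OC)OO2)OC1(C)C
F8 | step 14 | (3Z)-hex-3-enal | CC/C=C\CC=O
F9 | step 14 | (1E,4Z)-1-iodohepta-1,4-diene | CC/C=C\C/C=C/I
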